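**Plan**
- Retrosynthesis: ring C is opened at O1–C2 (cyclodehydration of a 2-hydroxyaryl 1,3-diketone). Then C4a–C4 and C3–C4 are cut together, so that C4 becomes one molecule of CO between a ring A aryl iodide and a ring B ketone enolate.
- Enabling feature: C4 is a lone carbonyl carbon between C4a (flanked by C5–OMe and C8a–O) and the methoxy-bearing C3. The alpha-methoxy ketone carries C2, C3, 3-OMe and ring B in one piece.
- Forward: 1,2,3,4-tetramethoxybenzene is hydroxylated, protected as the methoxymethyl ether and iodinated at its last ring carbon. 1,3-Dimethoxybenzene is methoxyacetylated. The two are joined with CO to the open diketone, and ring C closes last under acid.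
- Stereochemistry: the target has no stereocentre. C3 of the diketone forms racemic, is enolisable and is lost on aromatisation.

Key step: step 5

Assumption: the target is the achiral flavone 2-(2,4-dimethoxyphenyl)-3,5,6,7,8-pentamethoxy-4H-chromen-4-one; flavone numbering is used (ring A benzo, ring B aryl, ring C pyranone).

**Step 1**
Reactants: 1 1,2,3,4-tetramethoxybenzene
Product: 4 2,3,4,5-tetramethoxyphenol, via aryllithium 2 (not isolated), via arylboronate 3 (not isolated)
Conditions: n-BuLi, TMEDA, THF, 0 °C; B(OMe)3, −78 °C → rt; AcOH, 30% aq H2O2, 0 °C → rt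
Reagents that add atoms: hydrogen peroxide, OO (phenol oxygen); n-butyllithium, [Li]CCCC (lithium of 2 only); trimethyl borate, COB(OC)OC (boron and methoxy groups of 3 only)
Why: Directed ortho-metalation next to a methoxy group, borylation and peroxide oxidation (aryl shift from boron to oxygen) is the standard anisole-to-phenol sequence, and the two ring hydrogens of 1 are equivalent, so only one phenol can form.

**Step 2**
Reactants: 4 2,3,4,5-tetramethoxyphenol
Product: 5 1,2,3,4-tetramethoxy-5-(methoxymethoxy)benzene
Conditions: MOMCl, i-Pr2NEt, CH2Cl2, 0 °C → rt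
Reagents that add atoms: chloromethyl methyl ether, COCCl
Why: O-alkylation of the phenol with chloromethyl methyl ether and a hindered amine gives an acid-labile methoxymethyl ether that is also a strong directing group for the next metalation.

**Step 3**
Reactants: 5 1,2,3,4-tetramethoxy-5-(methoxymethoxy)benzene
Product: 7 1-iodo-2,3,4,5-tetramethoxy-6-(methoxymethoxy)benzene, via aryllithium 6 (not isolated)
Conditions: n-BuLi, THF, −78 → 0 °C; I2, THF, −78 °C → rt
Reagents that add atoms: iodine, I-I; n-butyllithium, [Li]CCCC (lithium of 6 only)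
Why: Directed ortho-metalation is site-specific because the only ring hydrogen lies between the methoxymethoxy and a methoxy group, and iodine converts the aryllithium into the aryl iodide.

**Step 4**
Reactants: 8 1,3-dimethoxybenzene; 9 methoxyacetyl chloride
Product: 10 1-(2,4-dimethoxyphenyl)-2-methoxyethanone
Conditions: AlCl3, CH2Cl2, −10 → 0 °C, cold aqueous quench
Reagents that add atoms: none
Why: Friedel–Crafts acylation of resorcinol dimethyl ether occurs at C4, para to one methoxy group and ortho to the other, and low temperature with a cold quench should limit chelation-assisted ortho-demethylation.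

**Step 5**
Reactants: 7 1-iodo-2,3,4,5-tetramethoxy-6-(methoxymethoxy)benzene; 10 1-(2,4-dimethoxyphenyl)-2-methoxyethanone
Product: 11 1-(2,4-dimethoxyphenyl)-2-methoxy-3-[2,3,4,5-tetramethoxy-6-(methoxymethoxy)phenyl]propane-1,3-dione (racemic)
Conditions: Pd(dba)2 (5 mol %), Ph2P(CH2)3PPh2 (dppp, 6 mol %), MgCl2, Et3N, CO (1 atm), 1,4-dioxane, 80 °C; dilute aqueous acid work-up
Reagents that add atoms: carbon monoxide, [C-]#[O+]
Why: Zerovalent palladium inserts into the C–I bond of 7, CO migrates in to give an aroyl complex of divalent palladium, the magnesium enolate formed from 10 by soft enolisation (MgCl2/Et3N, chelation through the carbonyl and the alpha-methoxy oxygen) displaces iodide, and reductive elimination forms C3–C4 next to the new C4a–C4 bond. The closest known reaction type is the palladium-catalysed carbonylative alpha-arylation of aryl alkyl ketones with aryl iodides to 1,3-diketones under Pd(dba)2 and dppp. No ring is closed; the chain stays open until step 6. The one new sp3 centre, C3, is not controlled: it forms racemic, is enolisable and is flattened in the final aromatisation. The step needs carbonylation ahead of direct alpha-arylation and C- ahead of O-acylation: CO insertion should be fast for an arylpalladium crowded by two ortho oxygens because it moves the metal one atom away from the ring, the chelating diphosphine is a poor ligand for direct arylation, and the magnesium-bound enolate reacts at carbon. Ketone 10 has a single enolisable position, and the product is held as its magnesium 1,3-diketonate, which blocks a second aroylation.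

**Step 6**
Reactants: 11 1-(2,4-dimethoxyphenyl)-2-methoxy-3-[2,3,4,5-tetramethoxy-6-(methoxymethoxy)phenyl]propane-1,3-dione
Product: 14 2-(2,4-dimethoxyphenyl)-3,5,6,7,8-pentamethoxy-4H-chromen-4-one, via free phenol diketone 12 (not isolated), via 2-hydroxyflavanone hemiketal 13 (not isolated)
Conditions: 3 M HCl in MeOH, 60 °C
Reagents that add atoms: none
Why: Acidic methanol transacetalises the methoxymethyl ether, the freed C8a phenol adds to the ring B ketone (6-exo-trig hemiketalisation, the only carbonyl that gives a six-membered ring) and loss of water gives the aromatic pyranone, as in the closing cyclodehydration of a Baker–Venkataraman flavone synthesis.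

**Compound list**
1 | 1,2,3,4-tetramethoxybenzene | COc1ccc(OC)c(OC)c1OC | starting material
2 | (2,3,4,5-tetramethoxyphenyl)lithium | [Li]c1cc(OC)c(OC)c(OC)c1OC | intermediate (not isolated)
3 | dimethyl (2,3,4,5-tetramethoxyphenyl)boronate | COB(OC)c1cc(OC)c(OC)c(OC)c1OC | intermediate (not isolated)
4 | 2,3,4,5-tetramethoxyphenol | COc1cc(O)c(OC)c(OC)c1OC | intermediate
5 | 1,2,3,4-tetramethoxy-5-(methoxymethoxy)benzene | COCOc1cc(OC)c(OC)c(OC)c1OC | intermediate
6 | [2,3,4,5-tetramethoxy-6-(methoxymethoxy)phenyl]lithium | [Li]c1c(OCOC)c(OC)c(OC)c(OC)c1OC | intermediate (not isolated)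
7 | 1-iodo-2,3,4,5-tetramethoxy-6-(methoxymethoxy)benzene | COCOc1c(I)c(OC)c(OC)c(OC)c1OC | intermediate
8 | 1,3-dimethoxybenzene | COc1cccc(OC)c1 | starting material
9 | methoxyacetyl chloride | COCC(=O)Cl | starting material
10 | 1-(2,4-dimethoxyphenyl)-2-methoxyethanone | COCC(=O)c1ccc(OC)cc1OC | intermediate
11 | 1-(2,4-dimethoxyphenyl)-2-methoxy-3-[2,3,4,5-tetramethoxy-6-(methoxymethoxy)phenyl]propane-1,3-dione (racemic, enolisable) | COCOc1c(OC)c(OC)c(OC)c(OC)c1C(=O)C(OC)C(=O)c1ccc(OC)cc1OC | intermediate
12 | 1-(2,4-dimethoxyphenyl)-3-(2-hydroxy-3,4,5,6-tetramethoxyphenyl)-2-methoxypropane-1,3-dione (racemic, enolisable) | COc1ccc(C(=O)C(OC)C(=O)c2c(O)c(OC)c(OC)c(OC)c2OC)c(OC)c1 | intermediate (not isolated)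
13 | 2-(2,4-dimethoxyphenyl)-2-hydroxy-3,5,6,7,8-pentamethoxychroman-4-one (racemic mixture of diastereomers) | COc1ccc(C2(O)Oc3c(OC)c(OC)c(OC)c(OC)c3C(=O)C2OC)c(OC)c1 | intermediate (not isolated)
14 | 2-(2,4-dimethoxyphenyl)-3,5,6,7,8-pentamethoxy-4H-chromen-4-one | COc1ccc(-c2oc3c(OC)c(OC)c(OC)c(OC)c3c(=O)c2OC)c(OC)c1 | target

**Total steps:** 6. **Longest linear sequence:** 5 (steps 1, 2, 3, 5, 6).

**Steps most likely to fail**

1. Step 5. Oxidative addition of the electron-rich, doubly ortho-oxygenated iodide may be too slow under CO, and the crowded aroyl palladium species may be captured slowly by the enolate. Reduction of the iodide and self-condensation of the ketone would then compete.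
   Fallback (Baker–Venkataraman route): it sets out from 5 and returns at 12.
   - 5 is lithiated as in step 3, and aryllithium 6 is acylated with N,2-dimethoxy-N-methylacetamide (THF, −78 °C → rt) to give 2-methoxy-1-[2,3,4,5-tetramethoxy-6-(methoxymethoxy)phenyl]ethanone F1.
   - HCl in MeOH at rt frees the phenol to give 1-(2-hydroxy-3,4,5,6-tetramethoxyphenyl)-2-methoxyethanone F2.
   - 2,4-Dimethoxybenzoyl chloride, pyridine and catalytic DMAP give 2-(methoxyacetyl)-3,4,5,6-tetramethoxyphenyl 2,4-dimethoxybenzoate F3.
   - KOH in pyridine at 50 °C (or LiN(SiMe3)2 in THF) moves the unhindered aroyl group from oxygen to the ketone alpha-carbon and delivers 12, which is closed to 14 under the acid conditions of step 6.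
   - Here C4a–C4 comes from the aryllithium acylation and C2–C3 from the intramolecular acyl transfer, so no intermolecular attack at a crowded carbonyl is needed.

2. Step 4. AlCl3 may strip the methyl group ortho to the new ketone through chelation, and the methoxyacetyl cation may lose CO to a methoxymethyl cation that alkylates the arene.
   Fallback: it sets out from 8 and returns at 10.
   - NBS in MeCN (0 °C → rt) gives 1-bromo-2,4-dimethoxybenzene F4.
   - Bromine–lithium exchange (n-BuLi, THF, −78 °C) gives (2,4-dimethoxyphenyl)lithium F5.
   - Addition to N,2-dimethoxy-N-methylacetamide gives 10 after aqueous work-up, with no Lewis acid involved.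

3. Step 1. Metalation directed by a single methoxy group may stay incomplete, and the very electron-rich para-methoxyphenol may be over-oxidised by peroxide towards a quinone while it is free in the oxidising medium.
   Fallback: it sets out from 1 and returns at 4.
   - Rieche formylation (Cl2CHOMe, TiCl4, CH2Cl2, 0 °C) gives 2,3,4,5-tetramethoxybenzaldehyde F6.
   - Baeyer–Villiger oxidation (3-chloroperoxybenzoic acid, CH2Cl2, 0 °C → rt) gives 2,3,4,5-tetramethoxyphenyl formate F7, in which the phenol stays masked until the oxidant is quenched.
   - Catalytic K2CO3 in MeOH releases 4.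

**Further compounds**
F1 | step 5 | 2-methoxy-1-[2,3,4,5-tetramethoxy-6-(methoxymethoxy)phenyl]ethanone | COCC(=O)c1c(OCOC)c(OC)c(OC)c(OC)c1OC
F2 | step 5 | 1-(2-hydroxy-3,4,5,6-tetramethoxyphenyl)-2-methoxyethanone | COCC(=O)c1c(O)c(OC)c(OC)c(OC)c1OC
F3 | step 5 | 2-(methoxyacetyl)-3,4,5,6-tetramethoxyphenyl 2,4-dimethoxybenzoate | COCC(=O)c1c(OC(=O)c2ccc(OC)cc2OC)c(OC)c(OC)c(OC)c1OC
F4 | step 4 | 1-bromo-2,4-dimethoxybenzene | COc1ccc(Br)c(OC)c1
F5 | step 4 | (2,4-dimethoxyphenyl)lithium | [Li]c1ccc(OC)cc1OC
F6 | step 1 | 2,3,4,5-tetramethoxybenzaldehyde | COc1cc(C=O)c(OC)c(OC)c1OC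
F7 | step 1 | 2,3,4,5-tetramethoxyphenyl formate | COc1cc(OC=O)c(OC)c(OC)c1OC
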